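## Structural features

The target is a monocyclic germacrane: one ten-membered carbocycle (C1–C10) with an E trisubstituted C1=C10 olefin (C14 methyl on C10), a 4,5-oxirane fused trans to the ring (C15 methyl on C4), a 3-methylbut-2-enoate on C3, an acetate on C6 and an isopropyl group on C7. Five stereocentres, C3 (S), C4 (R), C5 (R), C6 (R) and C7 (S), stand in an unbroken row on one flank of the ring; the olefin on the other flank is the only further stereoelement. The fragile groups are the trisubstituted epoxide that faces the olefin across the ring (acid invites transannular cyclisation), the two esters beside the oxirane (acyl shift, solvolysis) and the conjugated senecioate (deconjugation, strong base, hydride). The real difficulty is twofold: a strained E-cyclodecene must be closed, and a trans epoxide must be set between two oxygenated carbons with full relative control in a conformationally mobile ring. The key step exploits that the oxygen-bearing C6 lies 1,5 to C10 through C7–C8–C9: with C6 as a ketone the ring is a cyclodec-5-enone, the product of an oxy-Cope shift that makes C8–C9 and opens a cyclohexane C1–C2–C3–C4–C5–C6 across C1–C6. In that cyclohexane C3, C4 and C5 are ordinary ring stereocentres; only the 4,5-oxygens must be cis, because a six-membered ring cannot hold the trans oxirane, so C5 is inverted after the expansion. The substitution of this cyclohexane (oxygen on C3 cis-1,3 to the isopropenyl-bearing C1, methyl on the olefinic C4) is that of cis-carveol, so (S)-carvone supplies C1 and relays it to C3–C5. A menthane enone with the isopropenyl-bearing carbon α to the carbonyl would need the C3 oxygen through a dienolate that endangers that stereocentre.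

## Logic of the disconnections

22 to 21: the C5–O bond of the oxirane is cut, the C4–O bond stays. The trans epoxide then comes from a cis 4,5-diol by inversion at C5, and making it last spares it every later reagent. The demand is an anti arrangement of the C4 alkoxide and the C5 sulfonate in the ten-membered ring and a base that leaves two esters alone.

21 to 20 to 19: the S–O bond of the mesylate, then the two C–O bonds of the isopropylidene ketal. The secondary C5 hydroxyl is told from the tertiary C4 hydroxyl by sterics alone, and one ketal holds both oxygens cis through all organometallic steps. The demand is hydrolysis beside two esters without acyl shift.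

19 to 18 to 17 to 16: the acyl C–O bond at C3, the Si–O bond at C3 and the acyl C–O bond at C6. Esters cannot pass potassium hydride or an alkenylmetal, so they follow the ring expansion; the acetate goes on first because 16 has a single free hydroxyl, the senecioate after fluoride so that it meets neither fluoride nor hydride. The demand is acylation of hindered secondary alcohols without deconjugation.

16 to 15: the C6–H bond. C6 leaves the key step as a ketone, and this removes one stereocentre from the ring-forming problem. The demand is hydride delivery to one face (6R).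

15 to 12 (key step): C8–C9 is cut and C1–C6 is reconnected. The ten-membered ring with its E olefin becomes a cyclohexane in which C3, C4 and C5 are fixed by ring substituents and the two alkenyl groups are trans. The demand is a chair transition state with both alkenyl groups equatorial, and control of C7, which is made only on protonation of the enolate.

12 to 8 and 9: the C6–C7 bond. The alkenyl fragment brings C7, C8 and the isopropyl carbons in one piece. The demand is addition to the carbonyl trans to the isopropenyl group, without enolisation.

8 to 7 to 6: the Si–O bond; then the C9=C10 olefin and the C3 hydroxyl are rejoined as a C10–O ether with iodine on C9. The bridged ether masks the isopropenyl group, protects the C3 oxygen, locks C1 as a bridgehead and covers one face of the ring. The demand is that zinc spares the α-alkoxy ketone.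

6 to 5 to 4: the ketal C–O bonds, then the C4–O and C5–O bonds. Both oxygens come from one cis-dihydroxylation of an enone. The demand is attack on the face opposite the bridge, on an electron-poor olefin.

4 to 3: the C6=O bond, by oxidation of the allylic methylene next to C1. The demand is regioselection for the ring methylene over the methyl and the bridgehead position.

3 to 2 to 1: the C10–O and C9–I bonds, then the C3–H bond. This ends at a commercial enone that carries C1 in the right absolute sense. The demand is a cis-selective 1,2-reduction.

## Other disconnections considered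

Alternative 1: The cut is C5–C6. Forward, the open-chain aldehyde A2, an E alkenyl iodide that already holds the C3 senecioate and the C7 isopropyl, would be treated with CrCl2 and catalytic NiCl2; the alkenylchromium species adds to the C6 aldehyde and closes the dienol A1 (Nozaki–Hiyama–Kishi).
- In favour: both olefin geometries are fixed in the chain; divalent chromium tolerates the senecioate, so no late esterification is needed; C7 is set by ordinary acyclic chemistry, not by protonation of an enolate. On C7 and on the number of steps after ring closure (epoxidation and acetylation only) this plan is the better one.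
- Against: the ten-membered ring is closed end to end, against entropy and transannular strain, which calls for high dilution and a large excess of chromium. C6 is formed under 1,2-induction from C7 alone. The 4,5-epoxide must afterwards be placed on one face of A1; hydroxyl-directed epoxidation is chemoselective, but allylic strain from the C15 methyl points to the threo epoxy alcohol, while the target is erythro. C3 and C7 of A2 are isolated centres that each need their own asymmetric step.
- Comparison: on structure the chosen plan carries C3–C5 on a rigid six-membered template, while Alternative 1 has no template. On mechanism the sigmatropic shift is intramolecular and needs no dilution. On step economy the two are about equal, since A2 would take roughly as many steps as 12.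

Alternative 2: The cut is C7–C8, with the C12–O bond reconnected. The fourteen-membered lactone A4 (drawn with an E C7=C11 bond) would be converted with LiN(iPr)2 and Me3SiCl into its silyl ketene acetal, whose [3,3] shift forms C7–C8 and contracts the ring to A3 (Ireland–Claisen).
- In favour: a macrolactonisation replaces the hard carbocyclisation; both ring olefins are preset; C7 is made in a C–C bond-forming step with transfer from C6 and the olefin geometry. On C7 this is better than the chosen plan, and on the pericyclic, dilution-free ring-forming event it is its equal.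
- Against: A3 carries a carboxyl group on C8 that the target lacks (for example Barton decarboxylation, several steps) and an isopropenyl group that must be reduced beside two trisubstituted ring olefins. Chair and boat arrays compete in medium-ring ketene acetals, so which geometry of A4 gives 7S would have to be found. The epoxide and both esters are still to come.
- Comparison: the chosen oxy-Cope leaves no traceless group to remove and gives C6 already oxidised; step economy clearly favours the chosen plan.

Alternative 3: The move reconnects C5 to C10. The trans-fused eudesma-1,3-diene A6 would be irradiated at 254 nm at low temperature; conrotatory six-electron opening cleaves C5–C10 and gives the triene A5. With the silyloxy group on C3 the central bond of A5, which has the ring carbons cis, is E by the sequence rules, so A5 is named 1(10)E,2E,4E.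
- In favour: the bicyclic precursor is rigid, C6, C7 and the ring fusion can come from the lactone eudesmanes of the chiral pool, and one photon makes the ring and both trans ring olefins without a reagent. On the security of C7 and on the step count of the ring-forming event this plan is the better one.
- Against: the opening is reversible and competes with thermal reclosure and hydrogen shifts. A5 has an extra unsaturation: the enol ether must become the C3 carbinol and C4=C5 the epoxide of one absolute sense. The chiral-pool eudesmanes carry the C6 oxygen α and an oxidised C12, so inversion at C6 and deoxygenation to isopropyl come before the photolysis.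
- Comparison: both plans are pericyclic, but the anionic shift is driven to the enolate while the photochemical one stops at a stationary mixture. On structure Alternative 3 secures C6 and C7 and the chosen plan secures C3–C5. Overall step economy is not better than the chosen plan.

Key step: step 9

Remark: (S)-(+)-carvone (1) and 2-bromo-3-methylbut-1-ene (9) are taken as purchasable; the ether carbon made in step 2 (bearing CH3 and CH2I) is expected as a mixture of epimers, is written without descriptor in 3–6 and disappears in step 6.

Conventions: ring carbons of ten-membered compounds carry germacrane numbers and α/β as usually drawn; six-membered intermediates carry the locants of their names, and their carbons are also referred to by the germacrane numbers they acquire.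

Check of structures: in 12 and 15 the configurations at C3 and C4 are those of 22 and C5 is the opposite one, as the invertive closure requires; the isopropenyl-bearing carbon of 12 matches the stereocentre of 1; no structure of the route needed correction.

## Steps

Step 1
Reactants: 1 (S)-(+)-carvone, (5S)-2-methyl-5-(prop-1-en-2-yl)cyclohex-2-en-1-one
Product: 2 (1S,5S)-cis-carveol, (1S,5S)-2-methyl-5-(prop-1-en-2-yl)cyclohex-2-en-1-ol (hydroxyl cis to isopropenyl)
Conditions: NaBH4, CeCl3·7H2O, MeOH, −78 to 0 °C
Reagents that add atoms: none
Why: Luche 1,2-reduction; hydride enters the cerium-activated carbonyl axially, so the new carbinol (1S, the later C3) is cis to the isopropenyl group, and neither olefin is touched.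

Step 2
Reactants: 2 (1S,5S)-cis-carveol
Product: 3 (1S,5S)-7-(iodomethyl)-4,7-dimethyl-6-oxabicyclo[3.2.1]oct-3-ene (bridged iodo ether, epimers at C7 of the bicycle)
Conditions: I2, NaHCO3, MeCN, 0 °C, dark
Reagents that add atoms: iodine, [I][I]
Why: Iodoetherification; the iodonium ion of the isopropenyl group is captured 5-exo at its tertiary carbon by the cis-1,3 hydroxyl, while the ring olefin has no nucleophile within reach. One operation masks the isopropenyl group, protects the C3 oxygen, locks C1 as a bridgehead and lays a two-atom bridge over one face of the ring olefin.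

Step 3
Reactants: 3 bridged iodo ether
Product: 4 (1S,5S)-7-(iodomethyl)-4,7-dimethyl-6-oxabicyclo[3.2.1]oct-3-en-2-one
Conditions: CrO3, 3,5-dimethylpyrazole, CH2Cl2, −20 °C
Reagents that add atoms: chromium trioxide, O=[Cr](=O)=O
Why: Allylic C–H oxidation with the CrO3–3,5-dimethylpyrazole complex; the bridgehead C–H lies near the nodal plane of the olefin and the methyl is less reactive than the ring methylene, so the methylene next to C1 should become the conjugated ketone (the later C6). The primary neopentyl-type iodide is inert to hexavalent chromium.

Step 4
Reactants: 4 bicyclic enone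
Product: 5 (1S,3R,4S,5S)-3,4-dihydroxy-7-(iodomethyl)-4,7-dimethyl-6-oxabicyclo[3.2.1]octan-2-one (both hydroxyls on the face away from the O6–C7 bridge)
Conditions: K2OsO4·2H2O (5 mol %), N-methylmorpholine N-oxide, citric acid, t-BuOH–H2O, 25 °C
Reagents that add atoms: N-methylmorpholine N-oxide, C[N+]1([O-])CCOCC1; water, O
Why: Catalytic OsO4/N-oxide cis-dihydroxylation, run with citric acid as for electron-poor trisubstituted alkenes. As in other bicyclo[3.2.1]octenones the reagent should enter opposite the two-atom bridge, which sets C4 and C5 with both oxygens trans to the C3 oxygen.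

Step 5
Reactants: 5 diol
Product: 6 3,4-O-isopropylidene derivative of 5 (cis-fused dioxolane on the face away from the bridge)
Conditions: 2,2-dimethoxypropane, pyridinium p-toluenesulfonate (cat.), acetone, 25 °C
Reagents that add atoms: 2,2-dimethoxypropane, COC(C)(C)OC
Why: Acid-catalysed ketal exchange on a cis tertiary/secondary diol; early protection also blocks retro-aldol cleavage of the β-hydroxy ketone.

Step 6
Reactants: 6 acetonide iodo ether
Product: 7 4-hydroxy-2,3-(isopropylidenedioxy)-3-methyl-6-(prop-1-en-2-yl)cyclohexan-1-one (4-OH, 3-CH3 and 6-isopropenyl on the upper face, both dioxolane oxygens on the lower face)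
Conditions: Zn dust, AcOH, EtOH, 25 °C
Reagents that add atoms: none
Why: Boord-type reductive fragmentation; zinc inserts into the carbon–iodine bond and the β-alkoxide leaves, which returns the isopropenyl group and the C3 hydroxyl together. The α-ketal C–O bond should not be reduced by zinc at room temperature, and the released α-centre (C1) keeps its equatorial isopropenyl group.

Step 7
Reactants: 7 hydroxy ketone
Product: 8 4-(tert-butyldimethylsilyloxy)-2,3-(isopropylidenedioxy)-3-methyl-6-(prop-1-en-2-yl)cyclohexan-1-one (relative configuration as 7)
Conditions: TBSOTf, 2,6-lutidine, CH2Cl2, −78 °C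
Reagents that add atoms: tert-butyldimethylsilyl trifluoromethanesulfonate, CC(C)(C)[Si](C)(C)OS(=O)(=O)C(F)(F)F
Why: Silylation of a hindered secondary alcohol with the silyl triflate; at −78 °C with 2,6-lutidine the ketone should not be enol-silylated and C1 should not epimerise.

Step 8
Reactants: 8 silyloxy ketone; 9 2-bromo-3-methylbut-1-ene
Product: 12 4-(tert-butyldimethylsilyloxy)-2,3-(isopropylidenedioxy)-3-methyl-1-(3-methylbut-1-en-2-yl)-6-(prop-1-en-2-yl)cyclohexan-1-ol (1-OH cis to isopropenyl; the two alkenyl groups trans), via 3-methylbut-1-en-2-yllithium 10 (not isolated), via dichloro(3-methylbut-1-en-2-yl)cerium 11 (not isolated)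
Conditions: 9, t-BuLi (2 equiv), Et2O, −78 °C; CeCl3, THF, −78 °C; 8, −78 °C; H2O
Reagents that add atoms: none
Why: Bromine–lithium exchange, transmetalation to the less basic organocerium (trivalent cerium) and 1,2-addition to a hindered, enolisable α-alkoxy ketone. In the chair with isopropenyl and silyloxy equatorial the C4 methyl is axial and syn to the axial trajectory, so the bulky reagent should enter equatorially, trans to the isopropenyl group, leaving the new hydroxyl axial: the trans-1,2-dialkenyl array needed in step 9.

Step 9
Reactants: 12 trans-dialkenylcyclohexanol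
Product: 15 (1(10)E,7S)-3β-(tert-butyldimethylsilyloxy)-4α,5α-(isopropylidenedioxy)germacr-1(10)-en-6-one, via potassium alkoxide 13 (not isolated), via potassium enolate 14 (not isolated)
Conditions: KH, 18-crown-6, THF, 0 to 25 °C; AcOH–THF, −78 °C (inverse quench); crude ketone: DBU (cat.), toluene, 25 °C
Reagents that add atoms: none
Why: Anionic oxy-Cope rearrangement, a [3,3] sigmatropic shift of a 1,5-diene 3-alkoxide; the closest known class is the KH/18-crown-6 rearrangement of trans-1,2-dialkenylcyclohexanols to (E)-cyclodec-5-enones. KH converts the tertiary alcohol into 13, whose crown-separated alkoxide weakens the C1–C6 bond; C8–C9 forms between the two methylene termini as C1–C6 breaks, and enolate 14 is the sink. The ten-membered ring is closed by four-atom expansion of the cyclohexane, a pericyclic reorganisation and not an end-to-end cyclisation, so no dilution is needed. The chair transition state keeps both alkenyl groups equatorial and C2 pseudo-equatorial on C1, which fixes C1=C10 as E. C7 is the one new stereocentre and is made on protonation of 14; protonation from the ring periphery may give the 7-epimer, so the crude ketone is equilibrated with catalytic amidine towards the 7S epimer, in which the isopropyl group points outward in the crown conformer. C3, C4 and C5 pass unchanged, the ketal and the silyl ether are inert to KH, and the cis-fused dioxolane holds the C4–O bond out of alignment for β-elimination. The step needs the E olefin, secured by the trans-diequatorial dialkenyl array, and 7S, which rests on thermodynamic control.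

Step 10
Reactants: 15 ten-membered ketone
Product: 16 (1(10)E)-3β-(tert-butyldimethylsilyloxy)-4α,5α-(isopropylidenedioxy)germacr-1(10)-en-6β-ol
Conditions: LiBH(s-Bu)3, THF, −78 °C; H2O
Reagents that add atoms: none
Why: Reduction with a bulky, non-chelating hydride; Felkin–Anh addition on the side away from the C5–O bond of the α-alkoxy ketone should give the 5,6-threo alcohol, the 6β (6R) carbinol cis to the C7 isopropyl group. Silyl ether, ketal and olefin are inert.

Step 11
Reactants: 16 6β-alcohol
Product: 17 (1(10)E)-3β-(tert-butyldimethylsilyloxy)-4α,5α-(isopropylidenedioxy)germacr-1(10)-en-6β-yl acetate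
Conditions: Ac2O, 4-(dimethylamino)pyridine, pyridine, CH2Cl2, 25 °C
Reagents that add atoms: acetic anhydride, CC(=O)OC(C)=O
Why: Nucleophile-catalysed acetylation of the only free hydroxyl, a hindered secondary one; no stereocentre is touched.

Step 12
Reactants: 17 silyl ether acetate
Product: 18 (1(10)E)-3β-hydroxy-4α,5α-(isopropylidenedioxy)germacr-1(10)-en-6β-yl acetate
Conditions: Bu4NF, AcOH, THF, 25 °C
Reagents that add atoms: none
Why: Fluoride cleavage of the secondary silyl ether, buffered with acetic acid so that the acetate is neither cleaved nor shifted; the ketal is inert.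

Step 13
Reactants: 18 C3 alcohol
Product: 19 (1(10)E)-6β-acetoxy-4α,5α-(isopropylidenedioxy)germacr-1(10)-en-3β-yl 3-methylbut-2-enoate
Conditions: 3-methylbut-2-enoic acid, 2,4,6-trichlorobenzoyl chloride, Et3N, THF; then 18, 4-(dimethylamino)pyridine, toluene, 40 °C
Reagents that add atoms: 3-methylbut-2-enoic acid, CC(C)=CC(=O)O
Why: Yamaguchi esterification; the mixed anhydride is formed first and the hindered C3 alcohol is acylated under nucleophilic catalysis. Keeping free amine base away from the acylating agent limits deconjugation of the 3-methylbut-2-enoyl group.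

Step 14
Reactants: 19 ketal diester
Product: 20 (1(10)E)-6β-acetoxy-4α,5α-dihydroxygermacr-1(10)-en-3β-yl 3-methylbut-2-enoate
Conditions: AcOH–H2O (4:1), 45 °C
Reagents that add atoms: none
Why: Acid-catalysed hydrolysis of the dioxolane; both esters and the isolated trisubstituted olefin should tolerate warm aqueous acetic acid. The diol is used at once to limit acetyl shift from O6 to O5.

Step 15
Reactants: 20 diol diester
Product: 21 (1(10)E)-6β-acetoxy-4α-hydroxy-5α-(methanesulfonyloxy)germacr-1(10)-en-3β-yl 3-methylbut-2-enoate
Conditions: MsCl, Et3N, CH2Cl2, −10 °C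
Reagents that add atoms: methanesulfonyl chloride, CS(=O)(=O)Cl
Why: Sulfonylation through sulfene; the secondary C5 hydroxyl reacts and the tertiary C4 hydroxyl does not, so the two oxygens of the former diol are told apart without a protecting group.

Step 16
Reactants: 21 hydroxy mesylate
Product: 22 (1(10)E,3S,4R,5R,6R,7S)-6β-acetoxy-4α,5β-epoxygermacr-1(10)-en-3β-yl 3-methylbut-2-enoate (CNP0267399.1)
Conditions: KN(SiMe3)2 (1.05 equiv), THF, −78 to 0 °C
Reagents that add atoms: none
Why: Intramolecular Williamson etherification (3-exo-tet); the C4 alkoxide displaces the C5 mesylate from the rear, which inverts C5 to R, keeps C4 and turns the cis diol into the trans oxirane. One equivalent of a hindered amide base at low temperature removes the hydroxyl proton far faster than any C–H of the esters, and the epoxide meets no further reagent.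

## Compound list

1 | (S)-(+)-carvone | CC1=CC[C@@H](CC1=O)C(C)=C | starting material
2 | (1S,5S)-cis-carveol | CC1=CC[C@@H](C[C@@H]1O)C(C)=C | intermediate
3 | (1S,5S)-7-(iodomethyl)-4,7-dimethyl-6-oxabicyclo[3.2.1]oct-3-ene (C7 epimers) | CC1=CC[C@H]2C[C@@H]1OC2(C)CI | intermediate
4 | (1S,5S)-7-(iodomethyl)-4,7-dimethyl-6-oxabicyclo[3.2.1]oct-3-en-2-one | CC1=CC(=O)[C@H]2C[C@@H]1OC2(C)CI | intermediate
5 | (1S,3R,4S,5S)-3,4-dihydroxy-7-(iodomethyl)-4,7-dimethyl-6-oxabicyclo[3.2.1]octan-2-one | O=C1[C@H](O)[C@](C)(O)[C@@H]2C[C@H]1C(C)(CI)O2 | intermediate
6 | 3,4-O-isopropylidene derivative of 5 | O=C1[C@@H]2OC(C)(C)O[C@]2(C)[C@@H]3C[C@H]1C(C)(CI)O3 | intermediate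
7 | 4-hydroxy-2,3-(isopropylidenedioxy)-3-methyl-6-(prop-1-en-2-yl)cyclohexan-1-one | O=C1[C@@H]2OC(C)(C)O[C@]2(C)[C@@H](O)C[C@H]1C(C)=C | intermediate
8 | 4-(tert-butyldimethylsilyloxy)-2,3-(isopropylidenedioxy)-3-methyl-6-(prop-1-en-2-yl)cyclohexan-1-one | O=C1[C@@H]2OC(C)(C)O[C@]2(C)[C@@H](O[Si](C)(C)C(C)(C)C)C[C@H]1C(C)=C | intermediate
9 | 2-bromo-3-methylbut-1-ene | C=C(Br)C(C)C | starting material
10 | 3-methylbut-1-en-2-yllithium | [Li]C(=C)C(C)C | intermediate (not isolated)
11 | dichloro(3-methylbut-1-en-2-yl)cerium | Cl[Ce](Cl)C(=C)C(C)C | intermediate (not isolated)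
12 | trans-dialkenylcyclohexanol (oxy-Cope precursor) | O[C@@]1(C(=C)C(C)C)[C@@H]2OC(C)(C)O[C@]2(C)[C@@H](O[Si](C)(C)C(C)(C)C)C[C@H]1C(C)=C | intermediate
13 | potassium alkoxide of 12 | [K+].[O-][C@@]1(C(=C)C(C)C)[C@@H]2OC(C)(C)O[C@]2(C)[C@@H](O[Si](C)(C)C(C)(C)C)C[C@H]1C(C)=C | intermediate (not isolated)
14 | potassium enolate of 15 (C6=C7, ring carbons trans) | [K+].[O-]/C1=C(/C(C)C)CC/C(C)=C/C[C@H](O[Si](C)(C)C(C)(C)C)[C@@]2(C)OC(C)(C)O[C@@H]12 | intermediate (not isolated)
15 | (1(10)E,7S)-3β-silyloxy-4α,5α-(isopropylidenedioxy)germacr-1(10)-en-6-one | O=C1[C@@H]2OC(C)(C)O[C@]2(C)[C@@H](O[Si](C)(C)C(C)(C)C)C/C=C(\C)CC[C@H]1C(C)C | intermediate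
16 | 6β-alcohol of 15 | O[C@H]1[C@@H]2OC(C)(C)O[C@]2(C)[C@@H](O[Si](C)(C)C(C)(C)C)C/C=C(\C)CC[C@H]1C(C)C | intermediate
17 | 6β-acetate of 16 | CC(=O)O[C@H]1[C@@H]2OC(C)(C)O[C@]2(C)[C@@H](O[Si](C)(C)C(C)(C)C)C/C=C(\C)CC[C@H]1C(C)C | intermediate
18 | 3β-hydroxy 6β-acetate acetonide | CC(=O)O[C@H]1[C@@H]2OC(C)(C)O[C@]2(C)[C@@H](O)C/C=C(\C)CC[C@H]1C(C)C | intermediate
19 | 3β-senecioate 6β-acetate acetonide | CC(=O)O[C@H]1[C@@H]2OC(C)(C)O[C@]2(C)[C@@H](OC(=O)C=C(C)C)C/C=C(\C)CC[C@H]1C(C)C | intermediate
20 | 4α,5α-diol diester | CC(=O)O[C@H]1[C@H](O)[C@](C)(O)[C@@H](OC(=O)C=C(C)C)C/C=C(\C)CC[C@H]1C(C)C | intermediate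
21 | 5α-mesylate of 20 | CC(=O)O[C@H]1[C@H](OS(C)(=O)=O)[C@](C)(O)[C@@H](OC(=O)C=C(C)C)C/C=C(\C)CC[C@H]1C(C)C | intermediate
22 | (1(10)E,3S,4R,5R,6R,7S)-6β-acetoxy-4α,5β-epoxygermacr-1(10)-en-3β-yl 3-methylbut-2-enoate | CC(=O)O[C@H]1[C@H]2O[C@]2(C)[C@@H](OC(=O)C=C(C)C)C/C=C(\C)CC[C@H]1C(C)C | target

## Step count and least certain steps

Total: 16 steps. Longest linear sequence: 16 steps (1 to 22); fragment 9 is used as bought.

**Step 9 (key step).** Two things may go wrong. The hindered, oxygen-rich alkoxide may fragment or eliminate before it rearranges. Stereocontrol at C7 may be lost on protonation, and the base used to equilibrate C7 may also epimerise C5, whose hydrogen is made acidic by the neighbouring oxygen. Fallback, a neutral siloxy-Cope shift: from 12, silylation with N-(trimethylsilyl)imidazole gives the trimethylsilyl ether F1; heating in toluene in a sealed tube at about 220 °C should take F1 through the same chair array to the ten-membered trimethylsilyl enol ether F2; aqueous acetic acid in THF at 0 °C releases the ketone without any base and returns to the route at 15.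

**Step 8.** Facial selectivity may be poor, because attack trans to the isopropenyl group passes the axial C5 oxygen and the dioxolane; the basic reagent may also enolise the ketone. Fallback: from 6, the organocerium 11 is added to the bridged ketone, where the oxygen bridge with its quaternary carbon covers the face cis to the future isopropenyl carbon; this should give the tertiary alcohol F3. Zinc and acetic acid open the iodo ether to the diol F4, and TBSOTf with 2,6-lutidine silylates only the secondary hydroxyl, which returns to the route at 12.

**Step 10.** Hydride delivery may be unselective or reversed, because the C7 branch (Felkin preference for the other face) and the C5 oxygen pull in opposite directions. Fallback by inversion instead of selective reduction: from 15, if the 6α-alcohol F5 predominates, Mitsunobu esterification (PPh3, diisopropyl azodicarboxylate, 4-nitrobenzoic acid) gives the 6β 4-nitrobenzoate F6 with inversion; K2CO3 in MeOH cleaves it and returns to the route at 16.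

**Step 3.** Oxidation may stop short, attack the allylic methyl or over-oxidise, since radical-type allylic oxidations are sensitive to the substrate. Fallback by ene reaction and transposition: from 3, the Schenck ene reaction (O2, tetraphenylporphyrin, visible light, CH2Cl2) should take a ring-methylene hydrogen (cis effect) and give the tertiary allylic hydroperoxide F7, reduced in the same flask with PPh3 to the tertiary allylic alcohol F8; Babler–Dauben oxidative transposition with pyridinium chlorochromate (C5H5NH)[CrO3Cl] returns to the route at 4.

**Step 14.** The two acyloxy neighbours slow ketal hydrolysis, and more forcing acid invites acetyl shift from O6 to O5 or participation of the C1=C10 olefin. Fallback, unmasking the diol before any ester is present: from 15, aqueous acetic acid gives the dihydroxy ketone F9; MsCl and Et3N give the 5-mesylate F10; DBU in CH2Cl2 at 0 °C closes the trans epoxy ketone F11; Zn(BH4)2 in Et2O, by chelation between carbonyl and oxirane oxygen, should give the erythro epoxy alcohol F12; acetylation gives F13; Bu4NF with AcOH gives the epoxy alcohol F14; Yamaguchi esterification with 3-methylbut-2-enoic acid returns to the route at 22.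

**Step 16.** The C4 alkoxide may transfer an acyl group from a neighbouring ester, or the base may eliminate the mesylate. Fallback without base or sulfonate: from 20, Mitsunobu cyclodehydration (PPh3, diisopropyl azodicarboxylate, toluene) activates the secondary C5 hydroxyl and lets the tertiary C4 hydroxyl displace it with inversion, which returns to the route at 22.

## Further compounds

F1 | step 9 | trimethylsilyl ether of 12 | C[Si](C)(C)O[C@@]1(C(=C)C(C)C)[C@@H]2OC(C)(C)O[C@]2(C)[C@@H](O[Si](C)(C)C(C)(C)C)C[C@H]1C(C)=C
F2 | step 9 | trimethylsilyl enol ether of 15 | C[Si](C)(C)O/C1=C(/C(C)C)CC/C(C)=C/C[C@H](O[Si](C)(C)C(C)(C)C)[C@@]2(C)OC(C)(C)O[C@@H]12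
F3 | step 8 | adduct of 11 and 6 (tertiary alcohol, iodo ether intact, alkenyl on the face away from the bridge) | O[C@@]1(C(=C)C(C)C)[C@@H]2OC(C)(C)O[C@]2(C)[C@@H]3C[C@H]1C(C)(CI)O3
F4 | step 8 | desilyl 12 (1,4-diol) | O[C@@]1(C(=C)C(C)C)[C@@H]2OC(C)(C)O[C@]2(C)[C@@H](O)C[C@H]1C(C)=C
F5 | step 10 | 6α-epimer of 16 | O[C@@H]1[C@@H]2OC(C)(C)O[C@]2(C)[C@@H](O[Si](C)(C)C(C)(C)C)C/C=C(\C)CC[C@H]1C(C)C
F6 | step 10 | 6β 4-nitrobenzoate of 16 | O=C(O[C@H]1[C@@H]2OC(C)(C)O[C@]2(C)[C@@H](O[Si](C)(C)C(C)(C)C)C/C=C(\C)CC[C@H]1C(C)C)c1ccc(cc1)[N+](=O)[O-]
F7 | step 3 | 4-hydroperoxy-7-(iodomethyl)-4,7-dimethyl-6-oxabicyclo[3.2.1]oct-2-ene (hydroperoxy group away from the bridge) | C[C@]1(OO)C=C[C@H]2C[C@@H]1OC2(C)CI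
F8 | step 3 | 7-(iodomethyl)-4,7-dimethyl-6-oxabicyclo[3.2.1]oct-2-en-4-ol | C[C@]1(O)C=C[C@H]2C[C@@H]1OC2(C)CI
F9 | step 14 | 3β-silyloxy-4α,5α-dihydroxygermacr-1(10)-en-6-one | O=C1[C@H](O)[C@](C)(O)[C@@H](O[Si](C)(C)C(C)(C)C)C/C=C(\C)CC[C@H]1C(C)C
F10 | step 14 | 5α-mesylate of F9 | O=C1[C@H](OS(C)(=O)=O)[C@](C)(O)[C@@H](O[Si](C)(C)C(C)(C)C)C/C=C(\C)CC[C@H]1C(C)C
F11 | step 14 | 3β-silyloxy-4α,5β-epoxygermacr-1(10)-en-6-one | O=C1[C@H]2O[C@]2(C)[C@@H](O[Si](C)(C)C(C)(C)C)C/C=C(\C)CC[C@H]1C(C)C
F12 | step 14 | 3β-silyloxy-4α,5β-epoxygermacr-1(10)-en-6β-ol | O[C@H]1[C@H]2O[C@]2(C)[C@@H](O[Si](C)(C)C(C)(C)C)C/C=C(\C)CC[C@H]1C(C)C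
F13 | step 14 | 6β-acetate of F12 | CC(=O)O[C@H]1[C@H]2O[C@]2(C)[C@@H](O[Si](C)(C)C(C)(C)C)C/C=C(\C)CC[C@H]1C(C)C
F14 | step 14 | 6β-acetoxy-4α,5β-epoxygermacr-1(10)-en-3β-ol | CC(=O)O[C@H]1[C@H]2O[C@]2(C)[C@@H](O)C/C=C(\C)CC[C@H]1C(C)C
F0 | step 16 | none | none
A1 | alternative 1 | (1(10)E,4E)-6-hydroxygermacra-1(10),4-dien-3-yl 3-methylbut-2-enoate | O[C@H]1/C=C(\C)[C@@H](OC(=O)C=C(C)C)C/C=C(\C)CC[C@H]1C(C)C
A2 | alternative 1 | open-chain E alkenyl iodide aldehyde (C5 iodide, C6 aldehyde) | I/C=C(\C)[C@@H](OC(=O)C=C(C)C)C/C=C(\C)CC[C@H](C=O)C(C)C
A3 | alternative 2 | ten-membered E,E-diene with C7 isopropenyl and C8 carboxylic acid (C8 undefined) | CC(C)(C)[Si](C)(C)O[C@H]1/C=C(\C)[C@@H](OCc2ccc(OC)cc2)C/C=C(\C)CC(C(=O)O)[C@H]1C(C)=C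
A4 | alternative 2 | fourteen-membered allylic lactone (C7=C11 drawn E) | O=C1CC/C(C)=C/C[C@H](OCc2ccc(OC)cc2)/C(C)=C/[C@H](O[Si](C)(C)C(C)(C)C)/C=C(C)/CO1
A5 | alternative 3 | cyclodeca-1(10),2,4-triene 3-silyl enol ether 6-acetate (ring carbons cis at C2=C3) | CC(=O)O[C@H]1/C=C(\C)/C(O[Si](C)(C)C(C)(C)C)=C\C=C(/C)CC[C@H]1C(C)C
A6 | alternative 3 | trans-fused 3-silyloxyeudesma-1,3-dien-6β-yl acetate (H-5α, 10β-methyl) | CC(=O)O[C@H]1[C@H]2C(C)=C(O[Si](C)(C)C(C)(C)C)C=C[C@]2(C)CC[C@H]1C(C)C
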